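Target is made from two substrate, and in both earlier runs it drains away from the first reading on. We want to know how much of it stands at 40 h for each charge.

| flask | substrate | remark | time |
|---|---|---|---|
| theta | 11 mM | run made earlier |  |
| epsilon | 96 mM | run made earlier |  |
| north | 20 mM |  | 40 h |
| north-west | 40 mM |  | 40 h |
| south | 80 mM |  | 40 h |
| west | 150 mM |  | 40 h |

| run | time / h | target / % | substrate / % |
|---|---|---|---|
| theta | 6.00 | 33.5 | 51.7 |
| theta | 12.0 | 29.1 | 49.0 |
| theta | 20.0 | 25.7 | 42.8 |
| theta | 25.0 | 19.2 | 41.7 |
| theta | 30.0 | 20.4 | 41.0 |
| theta | 40.0 | 18.0 | 37.3 |
| epsilon | 3.00 | 75.3 | 12.4 |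
| epsilon | 5.00 | 69.0 | 13.1 |
| epsilon | 8.00 | 63.5 | 14.5 |
| epsilon | 15.0 | 46.5 | 13.9 |
| epsilon | 25.0 | 23.0 | 14.1 |
| epsilon | 40.0 | 7.9 | 7.8 |

(scatter of a reading: 1 percentage point)

- percent here means substrate units held: one target counts as two
- a reading or a percentage of target counts all its forms, free or not
- "hardly changes" means that all values lie within two and a half points (for a concentration: within two and a half percent of the largest)

1. amount of target at the end, in percent of the substrate charged for north, north-west, south, west, in this order
2. the shape of the row from first to last (rises, then falls / falls all the way / falls, then rises / hardly changes / rises all the way)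

In the theta run the ratio of [target] to the square of [substrate] stays level within the scatter, and the pooled readings give 56.6 L mol⁻¹. Call it K. We read this as a pre-equilibrium, so we follow one thing: the units in the pair, [substrate] plus twice [target].

The pair leaks. Between 5.00 h and 25.0 h of the epsilon run [substrate] reads near 13.3 mM while target falls in a straight line, 2.21 mM h⁻¹ in substrate units. We read that as crystals feeding a solution held near 10.0 mM of [target], so we take a pair above 33.5 mM to carry crystals. The theta run leaks 0.0967 mM h⁻¹ at a mean [substrate] of 4.89 mM, so the two leaks give an order of 3.13 in substrate, which we take as a cube. The epsilon leak over the cube of its [substrate], 0.258 L² mol⁻² s⁻¹, is what we carry: the leak coefficient a, units lost per hour over the cube of [substrate].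

Without crystals the leak integrates in closed form: 0.5/[substrate]^2 + 4K/[substrate] grows by a in each hour. North is charged below the crystal line. We reckon it from the [substrate] that K gives for its charge, 9.59 mM, down to 4.95 mM, which is 13.8% target. North-west stands 6.50 mM above the line, less than the 17.2 mM that epsilon lost by 5.00 h, so we start it on the line at once and get 8.74%. We let south follow the epsilon line until 18.3 h, then the integral, and get 7.67%. In our reckoning west stays above the line and gives 28.1%.

The forecast, which reads the epsilon plateau as “excess target sitting as a solid”, gives 13%, 9%, 7.5% and 26%, falls, then rises, the same shape as ours, with our west higher than its value.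

The flasks give 12.4%, 8.21%, 7.10% and 25.6%: falls, then rises.

    2 substrate ⇌ target (K = 55.0 L mol⁻¹, k = 0.0120 L mol⁻¹ s⁻¹)
    crystals ⇌ target, rate k2*(cs2 - [target]) while solid is left; crystals form when [target] > cs2 (solubility = 9.70 mM, k = 0.00370 s⁻¹)
    substrate + target → side product (k = 0.00170 L mol⁻¹ s⁻¹)

In north at 40 h substrate and dissolved target relax, by the step between them, with a half-life of 0.430 h, short against the time. Dissolved target in north is then made at 0.234 of the rate at which it is used up. Started from the 31.3% of substrate that north holds at 20.0 h, the integral with a gives 24.3% at 40.0 h, and north holds 23.9%. Started from the 16.0% of south at 20.0 h, with crystals at 0%, it gives 9.32%, and south holds 9.00%.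

The numbers in the tables come from a simulation for an exercise.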